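The rate constants were drawn at random within sensible limits; the rest is arithmetic.

The question is which temperature leaves the most X.E after the stated time, and whether temperature matters to it at all.

    L ⇌ E + Q (K1 = 0.00289 M, k1 = 0.375 s⁻¹, Ea1 = 69.0 kJ mol⁻¹, ΔH1 = −25.0 kJ mol⁻¹)
    X + E → X.E (k2 = 3000 M⁻¹ s⁻¹, Ea2 = 37.0 kJ mol⁻¹)
    Q → G (k3 = 0.00568 s⁻¹, Ea3 = 81.0 kJ mol⁻¹)
    L → Z (k4 = 1.06 × 10⁻⁵ s⁻¹, Ea4 = 102 kJ mol⁻¹)
    D ⇌ X, rate k5*(csat - [X]) (k5 = 0.0833 s⁻¹, csat = 21 mM)
    (constants at 25 °C)

| flask | L | D | temperature | time |
|---|---|---|---|---|
| beta | 0.30 M | 21 mM (held) | 25 °C | 1.0 min |
| eta | 0.30 M | 21 mM (held) | 10 °C | 1.0 min |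
| gamma | 0.30 M | 21 mM (held) | −5 °C | 1.0 min |
| theta | 0.30 M | 21 mM (held) | 40 °C | 1.0 min |

- the flask with the highest amount of X.E, in percent of the L charged ("all alike" if they lie within 1.5 percentage points) (beta / eta / gamma / theta / all alike)
- final X.E, as a percentage of the L charged, in beta
- final X.E, as a percentage of the L charged, in eta
- final X.E, as a percentage of the L charged, in gamma
- final X.E, as a percentage of the L charged, in theta

- at the start none of X is dissolved
- all constants are for 25 °C and move with temperature by the activation energies and enthalpies

Note for the bench: each flask starts with L and with D held, and none of X is dissolved. L splits into E and Q, X enters from D, and E captures X as X.E. While free X stays far below the saturation concentration, X enters at its highest rate, the transfer coefficient times that concentration, 0.105 M min⁻¹. Over 1.0 min this comes to 35.0 % of the L charged, and that share is the feed ceiling. The transfer step carries no activation energy in the scheme, so the ceiling does not move with the thermostat.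

The ceiling holds if the transfer is the rate-limiting step, and this is tested here in gamma, at −5 °C. In gamma, L splits at 0.300 M min⁻¹ at the start by the forward step alone, faster than X enters. Capture outruns the transfer, whose half-time is 8.32 s, as long as E stands above a crossing of 1.47 × 10⁻⁴ M, the transfer coefficient over the capture constant at that temperature. From this comparison of the starting rates, the reckoning by hand expects E to stand above that crossing, and so X.E just under the ceiling at each temperature, with the flasks alike. What should not be touched is the time and the charge of L: the ceiling rises with the first and falls with the second.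

The forecast gives all alike, with 34.85 % in beta, 34.77 % in eta, 34.6 % in gamma and 34.93 % in theta, X.E being “set by the dissolution ceiling”.

The simulation gives all alike, with 34.9 % in beta, 34.8 % in eta, 34.5 % in gamma and 34.9 % in theta.

In gamma at 1.00 min, free X has a capture half-life of 0.15 s, far shorter than the transfer half-time, E stands at 0.00812 M, above the crossing, and X.E reads 34.5 % against the ceiling of 35.0 %. A further flask like gamma but with 0.075 M of L has a ceiling of 140 %, more than its whole charge, and in that flask at 1.00 min E stands at 5.79 × 10⁻⁵ M, below the crossing, X at 0.0141 M and X.E at 62.8 %.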